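**Plan**
1. Target: (3S)-isoflavanquinone (CIP order at C3: C2 > quinone carbon > C4 > H). Chroman numbering O1, C2, C3, C4, C4a, C8a is used, and C1'–C6' for the ring that becomes the quinone (C1' bonded to C3).
2. First cut, the quinone: the C5' oxygen is added last by oxidation of a 2'-phenol with a free para position, so the quinone is carried as a 2-(benzyloxy)-3,4-dimethoxyphenyl group.
3. Second cut, the pyran ring at C3–C4 and O1–C2, after raising C2 to the carboxyl level. O1–C8a–C4a–C4 is the retron of an o-quinone methide of ring A (exocyclic C4, stabilized by the 7-OMe para to C4a), and C3 with its aryl group is the α-carbon of an arylacetic acid.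
4. Forward: acid 4 (3 steps from acetophenone 1) and silyl bromide 8 (3 steps from salicylaldehyde 5) carry the two arenes. The pyran ring is closed last by an isothiourea-catalysed Michael addition–lactonization (formal [4+2]) of the ammonium enolate of 4 with the fluoride-released o-quinone methide.
5. Stereochemistry: C3 is set in that step by the chiral isothiourea. The C2 carbonyl helper is then removed (i-Bu2AlH, then Et3SiH/BF3·OEt2) without reaction at C3, and debenzylation plus Teuber oxidation give the quinone.

Key step: step 7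

Assumption: the sense of induction in step 7 follows the accepted model for isothiourea-bound (Z)-ammonium enolates (1,5 O···S contact, attack anti to the pseudo-axial C2 phenyl), which assigns the 3S lactone to (2R,3S)-HyperBTM; if a trial run shows the opposite sense, the enantiomeric catalyst would be used.

**Step 1**
Reactants: 1 1-(2-hydroxy-3,4-dimethoxyphenyl)ethan-1-one
Product: 2 1-[2-(benzyloxy)-3,4-dimethoxyphenyl]ethan-1-one
Conditions: BnBr, K2CO3, DMF, 60 °C
Reagents that add atoms: benzyl bromide, BrCc1ccccc1
Why: Williamson etherification of the chelated ortho-hydroxy ketone should be clean, and the benzyl ether survives every later step until it is removed by hydrogenolysis just before the phenol is oxidized.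

**Step 2**
Reactants: 2 1-[2-(benzyloxy)-3,4-dimethoxyphenyl]ethan-1-one
Product: 3 2-[2-(benzyloxy)-3,4-dimethoxyphenyl]-1-(morpholin-4-yl)ethane-1-thione
Conditions: S8, morpholine, 130 °C
Reagents that add atoms: sulfur, S1SSSSSSS1; morpholine, C1COCCN1
Why: The Willgerodt–Kindler reaction moves the oxidized carbon of an aryl methyl ketone to the chain terminus and is well established for alkoxy-substituted acetophenones, whose ethers are inert to sulfur and morpholine.

**Step 3**
Reactants: 3 2-[2-(benzyloxy)-3,4-dimethoxyphenyl]-1-(morpholin-4-yl)ethane-1-thione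
Product: 4 [2-(benzyloxy)-3,4-dimethoxyphenyl]acetic acid
Conditions: KOH, EtOH/H2O, reflux; then aq. HCl
Reagents that add atoms: potassium hydroxide, [K+].[OH-]; water, O
Why: Alkaline hydrolysis of the thioamide is the standard second half of the Willgerodt–Kindler sequence and leaves aryl ethers untouched.

**Step 4**
Reactants: 5 2-hydroxy-4,5-dimethoxybenzaldehyde
Product: 6 2-[(tert-butyldimethylsilyl)oxy]-4,5-dimethoxybenzaldehyde
Conditions: TBSCl, imidazole, CH2Cl2, rt
Reagents that add atoms: tert-butyldimethylsilyl chloride, CC(C)(C)[Si](C)(C)Cl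
Why: Imidazole-mediated silylation masks the phenoxide that fluoride will later release to trigger o-quinone methide formation.

**Step 5**
Reactants: 6 2-[(tert-butyldimethylsilyl)oxy]-4,5-dimethoxybenzaldehyde
Product: 7 {2-[(tert-butyldimethylsilyl)oxy]-4,5-dimethoxyphenyl}methanol
Conditions: NaBH4, MeOH/THF, −10 °C
Reagents that add atoms: none
Why: Borohydride reduction of the aldehyde, run cold and briefly to suppress 1,4 O-to-O silyl migration.

**Step 6**
Reactants: 7 {2-[(tert-butyldimethylsilyl)oxy]-4,5-dimethoxyphenyl}methanol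
Product: 8 [2-(bromomethyl)-4,5-dimethoxyphenoxy](tert-butyl)dimethylsilane
Conditions: CBr4, PPh3, CH2Cl2, 0 °C; filtered through a short pad and used at once
Reagents that add atoms: carbon tetrabromide, BrC(Br)(Br)Br
Why: The Appel bromination works under neutral conditions, which the acid-sensitive, donor-substituted benzylic position requires.

**Step 7**
Reactants: 4 [2-(benzyloxy)-3,4-dimethoxyphenyl]acetic acid; 8 [2-(bromomethyl)-4,5-dimethoxyphenoxy](tert-butyl)dimethylsilane
Product: 11 (3S)-3-[2-(benzyloxy)-3,4-dimethoxyphenyl]-6,7-dimethoxychroman-2-one, via mixed pivalic anhydride 9 (not isolated), via ring A o-quinone methide 10 (not isolated)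
Conditions: t-BuCOCl, i-Pr2NEt, THF, 0 °C; then (2R,3S)-3-isopropyl-2-phenyl-3,4-dihydro-2H-benzo[4,5]thiazolo[3,2-a]pyrimidine ((2R,3S)-HyperBTM, 10 mol %), 8, CsF, 18-crown-6, −20 °C → 0 °C
Reagents that add atoms: none
Why: CsF removes the silyl group of 8 and the phenoxide expels bromide by 1,4-elimination, so that ring A is briefly dearomatized to the o-quinone methide 10 with an electrophilic exocyclic C4, while the isothiourea is acylated by 9 and deprotonated to the (Z)-ammonium enolate, held planar by the 1,5 O···S contact. The enolate α-carbon (C3) adds to C4 in an intermolecular Michael addition that restores the aromaticity of ring A, and the phenoxide O1 released in this way attacks the acylammonium carbon C2 in a 6-exo-trig lactonization that closes the ring and frees the catalyst. The closest known reaction type is the Lewis-base-catalysed Michael addition–lactonization (formal [4+2] cycloaddition) of arylacetic-acid-derived ammonium enolates with o-quinone methides. C3, the only new stereocenter, is fixed in the C–C bond formation by the catalyst, whose pseudo-axial C2 phenyl group covers one enolate face so that C4 arrives anti to it, which for (2R,3S)-HyperBTM should mean 3S. The step needs C- over O-alkylation (secured by the soft methide carbon), capture of 10 before it oligomerizes (secured by slow release from sparingly soluble CsF and by the stabilizing 6- and 7-methoxy groups) and no enolization of the α-aryl lactone (low temperature, no excess fluoride).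

**Step 8**
Reactants: 11 (3S)-3-[2-(benzyloxy)-3,4-dimethoxyphenyl]-6,7-dimethoxychroman-2-one
Product: 13 (3S)-3-[2-(benzyloxy)-3,4-dimethoxyphenyl]-6,7-dimethoxychromane, via aluminium lactolate 12 (not isolated)
Conditions: i-Bu2AlH, CH2Cl2, −78 °C; then Et3SiH (excess), BF3·OEt2, −78 → −30 °C
Reagents that add atoms: none
Why: Partial reduction of the dihydrocoumarin by i-Bu2AlH stops at the tetrahedral lactolate at −78 °C, and ionic hydrogenation (BF3·OEt2 ionizes C2–O to the cyclic oxocarbenium ion, Et3SiH delivers hydride to C2) removes the helper oxygen; C3 keeps its configuration as long as hydride capture outruns loss of the C3 proton, which the cold, silane-rich medium is meant to secure.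

**Step 9**
Reactants: 13 (3S)-3-[2-(benzyloxy)-3,4-dimethoxyphenyl]-6,7-dimethoxychromane
Product: 14 6-[(3S)-6,7-dimethoxychroman-3-yl]-2,3-dimethoxyphenol
Conditions: H2 (1 atm), Pd/C, EtOAc/MeOH, rt
Reagents that add atoms: none
Why: Hydrogenolysis of the aryl benzyl ether; the chroman has no benzylic C–O bond and no reducible group, so only the phenol should be unmasked.

**Step 10**
Reactants: 14 6-[(3S)-6,7-dimethoxychroman-3-yl]-2,3-dimethoxyphenol
Product: 15 2-[(3S)-6,7-dimethoxychroman-3-yl]-5,6-dimethoxycyclohexa-2,5-diene-1,4-dione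
Conditions: (KO3S)2NO, KH2PO4, acetone/H2O, 0 °C → rt
Reagents that add atoms: potassium nitrosodisulfonate, [K+].[K+].[O]N(S(=O)(=O)[O-])S(=O)(=O)[O-]
Why: Teuber oxidation: the nitroxide abstracts the phenolic hydrogen, a second equivalent adds at the free para carbon C5' and loses imidodisulfonate to give the p-quinone, while the fully etherified ring A and the C3 stereocenter should be untouched in the near-neutral buffer.

**Compound list**
1 | 1-(2-hydroxy-3,4-dimethoxyphenyl)ethan-1-one | CC(=O)c1ccc(OC)c(OC)c1O | starting material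
2 | 1-[2-(benzyloxy)-3,4-dimethoxyphenyl]ethan-1-one | CC(=O)c1ccc(OC)c(OC)c1OCc1ccccc1 | intermediate
3 | 2-[2-(benzyloxy)-3,4-dimethoxyphenyl]-1-(morpholin-4-yl)ethane-1-thione | COc1ccc(CC(=S)N2CCOCC2)c(OCc2ccccc2)c1OC | intermediate
4 | [2-(benzyloxy)-3,4-dimethoxyphenyl]acetic acid | COc1ccc(CC(=O)O)c(OCc2ccccc2)c1OC | intermediate
5 | 2-hydroxy-4,5-dimethoxybenzaldehyde | O=Cc1cc(OC)c(OC)cc1O | starting material
6 | 2-[(tert-butyldimethylsilyl)oxy]-4,5-dimethoxybenzaldehyde | O=Cc1cc(OC)c(OC)cc1O[Si](C)(C)C(C)(C)C | intermediate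
7 | {2-[(tert-butyldimethylsilyl)oxy]-4,5-dimethoxyphenyl}methanol | OCc1cc(OC)c(OC)cc1O[Si](C)(C)C(C)(C)C | intermediate
8 | [2-(bromomethyl)-4,5-dimethoxyphenoxy](tert-butyl)dimethylsilane | BrCc1cc(OC)c(OC)cc1O[Si](C)(C)C(C)(C)C | intermediate
9 | [2-(benzyloxy)-3,4-dimethoxyphenyl]acetic pivalic anhydride (formed in the flask) | COc1ccc(CC(=O)OC(=O)C(C)(C)C)c(OCc2ccccc2)c1OC | intermediate
10 | 3,4-dimethoxy-6-methylidenecyclohexa-2,4-dien-1-one, the o-quinone methide of ring A (formed in the flask) | C=C1C=C(OC)C(OC)=CC1=O | intermediate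
11 | (3S)-3-[2-(benzyloxy)-3,4-dimethoxyphenyl]-6,7-dimethoxychroman-2-one | COc1ccc([C@H]2C(=O)Oc3cc(OC)c(OC)cc3C2)c(OCc2ccccc2)c1OC | intermediate
12 | diisobutylaluminium alkoxide of (3S)-3-[2-(benzyloxy)-3,4-dimethoxyphenyl]-6,7-dimethoxychroman-2-ol, both C2 epimers (formed in the flask) | COc1ccc([C@H]2C(O[Al](CC(C)C)CC(C)C)Oc3cc(OC)c(OC)cc3C2)c(OCc2ccccc2)c1OC | intermediate
13 | (3S)-3-[2-(benzyloxy)-3,4-dimethoxyphenyl]-6,7-dimethoxychromane | COc1ccc([C@H]2COc3cc(OC)c(OC)cc3C2)c(OCc2ccccc2)c1OC | intermediate
14 | 6-[(3S)-6,7-dimethoxychroman-3-yl]-2,3-dimethoxyphenol | COc1ccc([C@H]2COc3cc(OC)c(OC)cc3C2)c(O)c1OC | intermediate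
15 | 2-[(3S)-6,7-dimethoxychroman-3-yl]-5,6-dimethoxycyclohexa-2,5-diene-1,4-dione | COC1=C(OC)C(=O)C([C@H]2COc3cc(OC)c(OC)cc3C2)=CC1=O | target

**Step count**
Total: 10 steps. Longest linear sequence: 7 steps (steps 1, 2, 3, 7, 8, 9, 10, or equally steps 4, 5, 6, 7, 8, 9, 10).

**Steps most likely to fail**

Step 7. The enantiopurity may erode through enolization of the α-aryl lactone or through a fluoride-promoted achiral addition, and the o-quinone methide may oligomerize before it is captured. The fallback replaces catalyst control by auxiliary control; it sets out from 4 and 8 and returns at 11. Acid 4 would be activated (t-BuCOCl, Et3N, THF, −20 °C) and joined to the lithium salt of (S)-4-benzyl-1,3-oxazolidin-2-one to give (4S)-4-benzyl-3-{[2-(benzyloxy)-3,4-dimethoxyphenyl]acetyl}-1,3-oxazolidin-2-one F1. Its chelated sodium (Z)-enolate (NaN(SiMe3)2, THF, −78 °C) would be alkylated by bromide 8 on the face away from the benzyl group (Evans alkylation) to give (4S)-4-benzyl-3-[(2S)-2-[2-(benzyloxy)-3,4-dimethoxyphenyl]-3-{2-[(tert-butyldimethylsilyl)oxy]-4,5-dimethoxyphenyl}propanoyl]-1,3-oxazolidin-2-one F2. Bu4NF buffered with AcOH would then free the phenol, which should displace the auxiliary by intramolecular acyl transfer and close the lactone 11.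

Step 8. C3 may racemize if the oxocarbenium ion reversibly loses the C3 proton to the conjugated 4H-chromene before hydride arrives, or the lactolate may collapse and be over-reduced. The fallback avoids any cation next to C3; it sets out from 11 and returns at 13. LiAlH4 (THF, 0 °C) would open the lactone to (2S)-2-[2-(benzyloxy)-3,4-dimethoxyphenyl]-3-(2-hydroxy-4,5-dimethoxyphenyl)propan-1-ol F3, and a Mitsunobu etherification (PPh3, DIAD, THF, 0 °C) of the phenol with the primary alcohol would reclose the ring at O1–C2 to give 13 without touching C3.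

Step 6. The donor-substituted benzylic bromide may ionize during isolation, with loss of the silyl group and oligomerization. The fallback uses a bench-stable precursor with a free phenol; it sets out from 5 and returns at 11 through the same o-quinone methide 10. NaBH4 (MeOH, 0 °C) would reduce 5 to 2-(hydroxymethyl)-4,5-dimethoxyphenol F4, and 4-MeC6H4SO2Na in aqueous HCO2H would convert it into 4,5-dimethoxy-2-{[(4-methylphenyl)sulfonyl]methyl}phenol F5. In step 7, F5 would replace 8 and Cs2CO3 would replace CsF, so that the phenoxide expels sulfinate instead of bromide.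

**Further compounds**
F1 | step 7 | (4S)-4-benzyl-3-{[2-(benzyloxy)-3,4-dimethoxyphenyl]acetyl}-1,3-oxazolidin-2-one | COc1ccc(CC(=O)N2[C@@H](Cc3ccccc3)COC2=O)c(OCc2ccccc2)c1OC
F2 | step 7 | (4S)-4-benzyl-3-[(2S)-2-[2-(benzyloxy)-3,4-dimethoxyphenyl]-3-{2-[(tert-butyldimethylsilyl)oxy]-4,5-dimethoxyphenyl}propanoyl]-1,3-oxazolidin-2-one | COc1ccc([C@H](Cc2cc(OC)c(OC)cc2O[Si](C)(C)C(C)(C)C)C(=O)N2[C@@H](Cc3ccccc3)COC2=O)c(OCc2ccccc2)c1OC
F3 | step 8 | (2S)-2-[2-(benzyloxy)-3,4-dimethoxyphenyl]-3-(2-hydroxy-4,5-dimethoxyphenyl)propan-1-ol | COc1ccc([C@H](Cc2cc(OC)c(OC)cc2O)CO)c(OCc2ccccc2)c1OC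
F4 | step 6 | 2-(hydroxymethyl)-4,5-dimethoxyphenol | OCc1cc(OC)c(OC)cc1O
F5 | step 6 | 4,5-dimethoxy-2-{[(4-methylphenyl)sulfonyl]methyl}phenol | Cc1ccc(S(=O)(=O)Cc2cc(OC)c(OC)cc2O)cc1
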